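## Retrosynthetic overview
1. Both acids are released last with fluoride from a bis[2-(trimethylsilyl)ethyl] ester, so the oxirane never meets acid.
2. The only ring, the oxirane (C4–O–C5), is formed second to last by catalyst-controlled epoxidation of C4=C5 in a (2E,4Z)-dienoate. Syn oxygen transfer turns 4Z into the cis C3/C6 relation.
3. The C12–C13 bond and both of its stereocentres come from a new Rh-catalysed enantioselective anti-borylative aldol reaction of a C1–C12 aldehyde, an acrylate and B2pin2 (CH2–B becomes CH2OH).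
4. C12 comes from a linear hydroformylation (C11–C12). C3–C4 comes from a Suzuki coupling of a Z-alkenyl iodide with a β-boryl butenoate.
5. C5–C6 and the 4Z geometry come from syn-carbocupration of propyne. C8–C9 comes from allylation of the triflate of (R)-3-bromo-2-methylpropan-1-ol, which supplies C7.

Assumption: the SMILES is read literally as (2E,4S,5R,7R,12R,13R), with C3 and C6 cis on the oxirane (the epoxide of a 4Z-diene). Atom numbers follow the tetradec-2-enedioic acid chain (C1 = enoic acid carbon, C14 = saturated acid carbon).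

## Route

Step 1
Reactants: 1 (R)-3-bromo-2-methylpropan-1-ol
Product: 2 (R)-3-bromo-2-methylpropyl trifluoromethanesulfonate
Conditions: Tf2O (1.1 equiv), 2,6-lutidine (1.2 equiv), CH2Cl2, −78 °C, 30 min; cold aqueous work-up, used crude
Reagents that add atoms: trifluoromethanesulfonic anhydride, O=S(=O)(OS(=O)(=O)C(F)(F)F)C(F)(F)F
Why: O-sulfonylation of a primary alcohol at low temperature, which leaves the purchased stereocentre (future C7) and the bromide untouched.

Step 2
Reactants: 2 (R)-3-bromo-2-methylpropyl trifluoromethanesulfonate; 3 allylmagnesium bromide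
Product: 4 (R)-6-bromo-5-methylhex-1-ene
Conditions: 3 (1.2 equiv), Li2CuCl4 (5 mol %), Et2O/THF, −78 → −20 °C
Reagents that add atoms: none
Why: Copper-catalysed sp3–sp3 Grignard cross-coupling (Kochi–Schlosser type), in which the primary triflate reacts far faster than the β-branched primary bromide below −20 °C, so C8–C9 forms and the bromide is kept for step 3.

Step 3
Reactants: 4 (R)-6-bromo-5-methylhex-1-ene; 5 propyne
Product: 9 (1Z,4R)-1-iodo-2,4-dimethylocta-1,7-diene, via Grignard reagent 6 (not isolated), via alkylcopper 7 (not isolated), via alkenylcopper 8 (not isolated)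
Conditions: Mg, Et2O, 35 °C; add to CuBr·SMe2 (1.0 equiv), Et2O/Me2S, −45 °C, 1 h; 5 (2 equiv), −25 °C, 3 h; I2 (1.1 equiv) in THF, −78 → 0 °C
Reagents that add atoms: iodine, II (the iodine of 9); magnesium, [Mg] (held in 6 only); CuBr·SMe2, Br[Cu].CSC (copper held in 7 and 8 only)
Why: Normant carbocupration, in which alkyl and copper add syn across propyne (alkyl to the internal carbon) so that C6 and Cu are cis, and iodinolysis with retention fixes the C5–C6 bond and the future 4Z geometry.

Step 4
Reactants: 10 but-2-ynoic acid; 11 2-(trimethylsilyl)ethanol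
Product: 12 2-(trimethylsilyl)ethyl but-2-ynoate
Conditions: DCC (1.05 equiv), DMAP (5 mol %), CH2Cl2, 0 °C → rt
Reagents that add atoms: none
Why: Steglich esterification under neutral conditions, which installs the fluoride-labile ester of C1.

Step 5
Reactants: 12 2-(trimethylsilyl)ethyl but-2-ynoate
Product: 13 2-(trimethylsilyl)ethyl (Z)-3-(4,4,5,5-tetramethyl-1,3,2-dioxaborolan-2-yl)but-2-enoate
Conditions: CuCl (3 mol %), NaOtBu (6 mol %), Xantphos (3 mol %), B2pin2 (1.1 equiv), MeOH (2 equiv), THF, rt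
Reagents that add atoms: bis(pinacolato)diboron, CC1(C)OB(OC1(C)C)B1OC(C)(C)C(C)(C)O1
Why: Copper-catalysed β-borylation of an ynoate, in which Cu–B adds syn with boron at the β-carbon and MeOH protonates C–Cu with retention, so boron ends trans to the ester (the future 2E geometry).

Step 6
Reactants: 9 (1Z,4R)-1-iodo-2,4-dimethylocta-1,7-diene; 13 2-(trimethylsilyl)ethyl (Z)-3-(4,4,5,5-tetramethyl-1,3,2-dioxaborolan-2-yl)but-2-enoate
Product: 14 2-(trimethylsilyl)ethyl (2E,4Z,7R)-3,5,7-trimethylundeca-2,4,10-trienoate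
Conditions: PdCl2(dppf) (5 mol %), K3PO4 (3 equiv), 13 (1.3 equiv), THF/H2O 10:1, 45 °C
Reagents that add atoms: none
Why: Suzuki–Miyaura coupling forms C3–C4 with retention at both sp2 partners, and the remote terminal alkene does not compete with transmetalation.

Step 7
Reactants: 14 2-(trimethylsilyl)ethyl (2E,4Z,7R)-3,5,7-trimethylundeca-2,4,10-trienoate
Product: 15 2-(trimethylsilyl)ethyl (2E,4Z,7R)-3,5,7-trimethyl-12-oxododeca-2,4-dienoate
Conditions: Rh(acac)(CO)2 (1 mol %), BIPHEPHOS (3 mol %), CO/H2 1:1 (10 bar), toluene, 60 °C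
Reagents that add atoms: carbon monoxide, [C-]#[O+]
Why: Linear-selective rhodium hydroformylation with a bulky bisphosphite, in which only the monosubstituted C10=C11 alkene binds and inserts, giving C12 as the aldehyde while the hindered trisubstituted dienoate stays untouched.

Step 8
Reactants: 16 acryloyl chloride; 11 2-(trimethylsilyl)ethanol
Product: 17 2-(trimethylsilyl)ethyl acrylate
Conditions: Et3N (1.2 equiv), BHT (trace), CH2Cl2, 0 °C
Reagents that add atoms: none
Why: Simple O-acylation of a primary alcohol by an acid chloride.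

Step 9
Reactants: 15 2-(trimethylsilyl)ethyl (2E,4Z,7R)-3,5,7-trimethyl-12-oxododeca-2,4-dienoate; 17 2-(trimethylsilyl)ethyl acrylate
Product: 19 bis[2-(trimethylsilyl)ethyl] (2E,4Z,7R,12R,13R)-12-hydroxy-13-(hydroxymethyl)-3,5,7-trimethyltetradeca-2,4-dienedioate, via bis-boryl aldolate 18 (not isolated)
Conditions: [(S,S)-iPr-Phebox]Rh(OAc)2(OH2) (2 mol %; Phebox = 2,6-bis(4-isopropyloxazolin-2-yl)phenyl), NaOtBu (5 mol %), 17 (1.5 equiv), B2pin2 (1.3 equiv, added over 4 h), toluene, 40 °C; then NaBO3·4H2O, THF/H2O, rt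
Reagents that add atoms: bis(pinacolato)diboron, CC1(C)OB(OC1(C)C)B1OC(C)(C)C(C)(C)O1 (both boryl groups of 18); sodium perborate, [Na+].[O-]OB=O (the oxygen of the CH2OH group of 19)
Why: Proposed new method: an enantioselective, anti-selective three-component borylative aldol reaction. Acetate/alkoxide-assisted transmetalation of B2pin2 gives a trivalent rhodium boryl held in the C2-symmetric NCN pincer. Borylrhodation of the unhindered acrylate 17, far faster than addition to the β,β-disubstituted dienoate of 15, gives the same type of rhodium enolate as the hydride-initiated reaction. That enolate adds to the aldehyde through a closed chair transition state, so C12–C13 forms anti and both centres are set by the catalyst. The (S,S) complex is chosen because it gives the (2R)-anti series in the hydride reaction, and the (R,R) complex is equally accessible if the sense is opposite. The rhodium aldolate is released by σ-bond metathesis with B2pin2, and slow diboron addition keeps the achiral boron-enolate pathway down. The CH2–B group is a hydroxyl surrogate that cannot leave by β-elimination as an alkoxy group would, and perborate converts it into CH2OH. Closest known reaction types: the Rh(Phebox)-catalysed anti-selective reductive aldol reaction of acrylates with hydrosilanes, the Rh(Phebox)-catalysed conjugate borylation of enoates, and the racemic copper-catalysed borylation/aldol domino reaction.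

Step 10
Reactants: 19 bis[2-(trimethylsilyl)ethyl] (2E,4Z,7R,12R,13R)-12-hydroxy-13-(hydroxymethyl)-3,5,7-trimethyltetradeca-2,4-dienedioate
Product: 20 bis[2-(trimethylsilyl)ethyl] (2E,4S,5R,7R,12R,13R)-4,5-epoxy-12-hydroxy-13-(hydroxymethyl)-3,5,7-trimethyltetradec-2-enedioate
Conditions: ent-Shi ketone (L-fructose-derived diketal ketone, from L-sorbose; 30 mol %), Oxone (2KHSO5·KHSO4·K2SO4), K2CO3, Bu4NHSO4 (cat.), MeCN/CH2(OMe)2–aq Na2B4O7/Na2EDTA buffer (pH 10.5), 0 °C
Reagents that add atoms: potassium peroxymonosulfate (active part of Oxone), [K+].[O-]S(=O)(=O)OO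
Why: Shi asymmetric epoxidation, in which the electrophilic chiral dioxirane attacks only the electron-richer C4=C5 bond (C2=C3 is deactivated by the ester), syn oxygen transfer makes C3 and C6 cis, and because the spiro transition state places the lone vinylic C4–H at the catalyst wall the D-series ketone gives 4R at such CH carbons, so the L-series ketone gives (4S,5R).

Step 11
Reactants: 20 bis[2-(trimethylsilyl)ethyl] (2E,4S,5R,7R,12R,13R)-4,5-epoxy-12-hydroxy-13-(hydroxymethyl)-3,5,7-trimethyltetradec-2-enedioate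
Product: 22 (2E,4S,5R,7R,12R,13R)-4,5-epoxy-12-hydroxy-13-(hydroxymethyl)-3,5,7-trimethyltetradec-2-enedioic acid (CNP0468463.4), via bis(tetrabutylammonium) dicarboxylate 21 (not isolated)
Conditions: Bu4NF (5 equiv), THF, 0 °C → rt; then cold aq H3PO4/NaH2PO4 (pH 3.5–4), EtOAc extraction
Reagents that add atoms: tetrabutylammonium fluoride, CCCC[N+](CCCC)(CCCC)CCCC.[F-] (cation held in 21 only)
Why: Fluoride-induced β-silyl fragmentation of both 2-(trimethylsilyl)ethyl esters to carboxylate, ethene and Me3SiF under non-acidic conditions, which spares the oxirane and all five stereocentres, and the 2E geometry keeps the C1 carboxylate away from C4.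

## Compound list
1 | (R)-3-bromo-2-methylpropan-1-ol | BrC[C@H](C)CO | starting material
2 | (R)-3-bromo-2-methylpropyl trifluoromethanesulfonate | BrC[C@H](C)COS(=O)(=O)C(F)(F)F | intermediate
3 | allylmagnesium bromide | C=CC[Mg]Br | starting material
4 | (R)-6-bromo-5-methylhex-1-ene | BrC[C@H](C)CCC=C | intermediate
5 | propyne | CC#C | starting material
6 | [(R)-2-methylhex-5-en-1-yl]magnesium bromide | Br[Mg]C[C@H](C)CCC=C | intermediate
7 | [(R)-2-methylhex-5-en-1-yl]copper (MgBr2/SMe2 complex) | [Cu]C[C@H](C)CCC=C | intermediate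
8 | [(1Z,4R)-2,4-dimethylocta-1,7-dien-1-yl]copper | [Cu]/C=C(/C)C[C@H](C)CCC=C | intermediate
9 | (1Z,4R)-1-iodo-2,4-dimethylocta-1,7-diene | I/C=C(/C)C[C@H](C)CCC=C | intermediate
10 | but-2-ynoic acid | CC#CC(=O)O | starting material
11 | 2-(trimethylsilyl)ethanol | OCC[Si](C)(C)C | starting material
12 | 2-(trimethylsilyl)ethyl but-2-ynoate | CC#CC(=O)OCC[Si](C)(C)C | intermediate
13 | 2-(trimethylsilyl)ethyl (Z)-3-(4,4,5,5-tetramethyl-1,3,2-dioxaborolan-2-yl)but-2-enoate | C/C(=C\C(=O)OCC[Si](C)(C)C)B1OC(C)(C)C(C)(C)O1 | intermediate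
14 | 2-(trimethylsilyl)ethyl (2E,4Z,7R)-3,5,7-trimethylundeca-2,4,10-trienoate | C/C(=C\C(=O)OCC[Si](C)(C)C)/C=C(/C)C[C@H](C)CCC=C | intermediate
15 | 2-(trimethylsilyl)ethyl (2E,4Z,7R)-3,5,7-trimethyl-12-oxododeca-2,4-dienoate | C/C(=C\C(=O)OCC[Si](C)(C)C)/C=C(/C)C[C@H](C)CCCCC=O | intermediate
16 | acryloyl chloride | C=CC(=O)Cl | starting material
17 | 2-(trimethylsilyl)ethyl acrylate | C=CC(=O)OCC[Si](C)(C)C | intermediate
18 | bis[2-(trimethylsilyl)ethyl] (2E,4Z,7R,12R,13R)-3,5,7-trimethyl-12-[(pinacolatoboryl)oxy]-13-[(pinacolatoboryl)methyl]tetradeca-2,4-dienedioate | C/C(=C\C(=O)OCC[Si](C)(C)C)/C=C(/C)C[C@H](C)CCCC[C@@H](OB1OC(C)(C)C(C)(C)O1)[C@@H](CB2OC(C)(C)C(C)(C)O2)C(=O)OCC[Si](C)(C)C | intermediate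
19 | bis[2-(trimethylsilyl)ethyl] (2E,4Z,7R,12R,13R)-12-hydroxy-13-(hydroxymethyl)-3,5,7-trimethyltetradeca-2,4-dienedioate | C/C(=C\C(=O)OCC[Si](C)(C)C)/C=C(/C)C[C@H](C)CCCC[C@@H](O)[C@@H](CO)C(=O)OCC[Si](C)(C)C | intermediate
20 | bis[2-(trimethylsilyl)ethyl] (2E,4S,5R,7R,12R,13R)-4,5-epoxy-12-hydroxy-13-(hydroxymethyl)-3,5,7-trimethyltetradec-2-enedioate | C/C(=C\C(=O)OCC[Si](C)(C)C)[C@@H]1O[C@]1(C)C[C@H](C)CCCC[C@@H](O)[C@@H](CO)C(=O)OCC[Si](C)(C)C | intermediate
21 | bis(tetrabutylammonium) salt of 22 | C/C(=C\C(=O)[O-])[C@@H]1O[C@]1(C)C[C@H](C)CCCC[C@@H](O)[C@@H](CO)C(=O)[O-].CCCC[N+](CCCC)(CCCC)CCCC.CCCC[N+](CCCC)(CCCC)CCCC | intermediate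
22 | (2E,4S,5R,7R,12R,13R)-4,5-epoxy-12-hydroxy-13-(hydroxymethyl)-3,5,7-trimethyltetradec-2-enedioic acid | C/C(=C\C(=O)O)[C@@H]1O[C@]1(C)C[C@H](C)CCCC[C@@H](O)[C@@H](CO)C(=O)O | target

## Step count and risks
Total steps: 11. Longest linear sequence: 8 (steps 1, 2, 3, 6, 7, 9, 10, 11).

**Step 3 (carbocupration).** A β-branched alkylcopper may add slowly to propyne, or the alkenylcopper may be protonated by excess alkyne, which would cost yield or Z purity.
- The fallback sets out from 4 (through 6) and 5 and comes back at 9. It fixes the geometry by haloboration instead of carbometalation.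
- Propyne 5 is syn-bromoborated with BBr3 (CH2Cl2, −78 °C → rt) to (Z)-(2-bromoprop-1-en-1-yl)dibromoborane F1.
- Pinacol converts this into the bromoalkenyl pinacol boronate F2.
- Grignard reagent 6 is transmetalated with ZnBr2 to the alkylzinc bromide F3.
- Negishi coupling of F3 at the C–Br bond of F2 (Pd(PtBu3)2, 2 mol %, THF, rt) proceeds with retention and gives the (Z)-alkenyl boronate F4.
- I2/NaOH (THF/H2O, 0 °C) exchanges boron for iodine with retention to give 9.

**Step 9 (new borylative aldol reaction).** Three failure modes are foreseeable: borylation of the aldehyde, an unselective background aldol reaction through the pinacolboron enolate, or insufficient anti selectivity with the primary-alkyl acrylate.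
- The fallback uses known chemistry only, sets out from 14 and comes back at 19. The stereodiad is built on a five-carbon piece and joined by metathesis.
- Commercial 2-(trimethylsilyl)ethyl acetate is converted (LiN(iPr)2, Me3SiCl, THF, −78 °C) into its silyl ketene acetal F5.
- A catalytic enantioselective Mukaiyama acetate aldol reaction with acrolein follows. It uses Ti(OiPr)4, a tridentate binaphthyl Schiff-base ligand and 3,5-di-tert-butylsalicylic acid, with the ligand enantiomer that delivers the S carbinol. This gives the silyl ether F6.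
- Dilute acid cleaves F6 to the (S)-hydroxy ester F7.
- Fráter–Seebach-type dianion formation (LiN(iPr)2, 2.2 equiv, −78 → −20 °C) and trapping with monomeric formaldehyde gives the anti diol ester F8.
- Cross-metathesis of 14 with F8 (second-generation Hoveyda–Grubbs catalyst, 1,4-benzoquinone, CH2Cl2, 40 °C) gives the (10E)-trienedioate F9.
- Diimide (2-nitrobenzenesulfonyl hydrazide, Et3N, CH2Cl2, rt) saturates only the disubstituted C10=C11 bond to give 19.

**Step 10 (Shi epoxidation).** The twisted, hindered 4Z-diene may react slowly or with poor face selectivity.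
- The fallback sets out from 9 and comes back at 20. It sets the oxirane by hydroxyl-directed epoxidation before the enoate exists.
- Compound 9 is lithiated (t-BuLi, 2 equiv, Et2O, −78 °C) and trapped with (CH2O)n to give the (Z)-allylic alcohol F10.
- Sharpless epoxidation (Ti(OiPr)4, L-(+)-diethyl tartrate, t-BuOOH, 4 Å sieves, CH2Cl2, −20 °C; the nerol-type case, which gives 2S,3R) affords the epoxy alcohol F11.
- Dess–Martin periodinane/NaHCO3 gives the epoxy aldehyde F12.
- MeMgBr (THF, −78 °C) gives the carbinol F13 as an epimer mixture.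
- A second Dess–Martin oxidation gives the epoxy methyl ketone F14.
- Diethylphosphonoacetic acid and 11 (DCC, DMAP) give the phosphonate F15.
- Horner–Wadsworth–Emmons reaction of F14 with F15 (NaH, THF, 0 °C → rt) gives the (E)-epoxy enoate F16.
- The conditions of step 7 give the epoxy aldehyde F17.
- The conditions of step 9 give 20 through the bis-boryl aldolate F18.
- The epoxy enoate is expected to survive step 9 because its β-carbon is fully substituted and SN2′ attack would have to occur at the electronically mismatched α-carbon. This exposure is why the order is only the fallback.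

## Further compounds
F1 | step 3 | (Z)-(2-bromoprop-1-en-1-yl)dibromoborane | Br/C(C)=C\B(Br)Br
F2 | step 3 | 2-[(Z)-2-bromoprop-1-en-1-yl]-4,4,5,5-tetramethyl-1,3,2-dioxaborolane | Br/C(C)=C\B1OC(C)(C)C(C)(C)O1
F3 | step 3 | [(R)-2-methylhex-5-en-1-yl]zinc bromide | Br[Zn]C[C@H](C)CCC=C
F4 | step 3 | 2-[(1Z,4R)-2,4-dimethylocta-1,7-dien-1-yl]-4,4,5,5-tetramethyl-1,3,2-dioxaborolane | CC1(C)OB(/C=C(/C)C[C@H](C)CCC=C)OC1(C)C
F5 | step 9 | 1-[2-(trimethylsilyl)ethoxy]-1-(trimethylsilyloxy)ethene | C=C(O[Si](C)(C)C)OCC[Si](C)(C)C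
F6 | step 9 | 2-(trimethylsilyl)ethyl (S)-3-(trimethylsilyloxy)pent-4-enoate | C=C[C@@H](O[Si](C)(C)C)CC(=O)OCC[Si](C)(C)C
F7 | step 9 | 2-(trimethylsilyl)ethyl (S)-3-hydroxypent-4-enoate | C=C[C@@H](O)CC(=O)OCC[Si](C)(C)C
F8 | step 9 | 2-(trimethylsilyl)ethyl (2R,3R)-3-hydroxy-2-(hydroxymethyl)pent-4-enoate | C=C[C@@H](O)[C@@H](CO)C(=O)OCC[Si](C)(C)C
F9 | step 9 | bis[2-(trimethylsilyl)ethyl] (2E,4Z,7R,10E,12R,13R)-12-hydroxy-13-(hydroxymethyl)-3,5,7-trimethyltetradeca-2,4,10-trienedioate | C/C(=C\C(=O)OCC[Si](C)(C)C)/C=C(/C)C[C@H](C)CC/C=C/[C@@H](O)[C@@H](CO)C(=O)OCC[Si](C)(C)C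
F10 | step 10 | (2Z,5R)-3,5-dimethylnona-2,8-dien-1-ol | OC/C=C(/C)C[C@H](C)CCC=C
F11 | step 10 | [(2S,3R)-3-methyl-3-[(2R)-2-methylhex-5-en-1-yl]oxiran-2-yl]methanol | OC[C@@H]1O[C@]1(C)C[C@H](C)CCC=C
F12 | step 10 | (2R,3R)-3-methyl-3-[(2R)-2-methylhex-5-en-1-yl]oxirane-2-carbaldehyde | O=C[C@@H]1O[C@]1(C)C[C@H](C)CCC=C
F13 | step 10 | 1-[(2S,3R)-3-methyl-3-[(2R)-2-methylhex-5-en-1-yl]oxiran-2-yl]ethan-1-ol (both carbinol epimers) | CC(O)[C@@H]1O[C@]1(C)C[C@H](C)CCC=C
F14 | step 10 | 1-[(2R,3R)-3-methyl-3-[(2R)-2-methylhex-5-en-1-yl]oxiran-2-yl]ethan-1-one | CC(=O)[C@@H]1O[C@]1(C)C[C@H](C)CCC=C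
F15 | step 10 | 2-(trimethylsilyl)ethyl 2-(diethoxyphosphoryl)acetate | CCOP(=O)(CC(=O)OCC[Si](C)(C)C)OCC
F16 | step 10 | 2-(trimethylsilyl)ethyl (2E)-3-[(2S,3R)-3-methyl-3-[(2R)-2-methylhex-5-en-1-yl]oxiran-2-yl]but-2-enoate | C/C(=C\C(=O)OCC[Si](C)(C)C)[C@@H]1O[C@]1(C)C[C@H](C)CCC=C
F17 | step 10 | 2-(trimethylsilyl)ethyl (2E)-3-[(2S,3R)-3-methyl-3-[(2R)-2-methyl-7-oxoheptyl]oxiran-2-yl]but-2-enoate | C/C(=C\C(=O)OCC[Si](C)(C)C)[C@@H]1O[C@]1(C)C[C@H](C)CCCCC=O
F18 | step 10 | bis[2-(trimethylsilyl)ethyl] (2E,4S,5R,7R,12R,13R)-4,5-epoxy-3,5,7-trimethyl-12-[(pinacolatoboryl)oxy]-13-[(pinacolatoboryl)methyl]tetradec-2-enedioate | C/C(=C\C(=O)OCC[Si](C)(C)C)[C@@H]1O[C@]1(C)C[C@H](C)CCCC[C@@H](OB2OC(C)(C)C(C)(C)O2)[C@@H](CB3OC(C)(C)C(C)(C)O3)C(=O)OCC[Si](C)(C)C
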